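**Retrosynthetic overview**
1. The target is methyl 3-angeloyloxy-8-oxo-cis-eremophil-6-en-12-oate. The angelate on the C3 hydroxyl and the oxidation and methylation at C12 are left to the end, so the core needed is the cis-fused 3-hydroxy enone with C12 as a silyl-protected alcohol.
2. Structural feature used: ring B (C5–C6=C7–C8(=O)–C9–C10) has the same ring atoms as a δ-lactone C5–C6–O–C8(=O)–C9–C10 except at one position, and C7, the carbon that stands where that oxygen is, is the atom that carries the C11(C13)–C12 side chain.
3. Key disconnection: C7–C8 and C6=C7 are cut together. C7, C11, C12 and C13 come from a Roche-ester-derived phosphonate; C6 (aldehyde masked as a methyl lactol ether) and C8 (lactone carbonyl) come from a cis-fused methoxy lactone. Acylation followed by intramolecular Horner–Wadsworth–Emmons olefination closes ring B.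
4. Methoxy lactone: ring A by an enantioselective Diels–Alder reaction of (E)-2-methylbut-2-enal with methyl (3E)-hexa-3,5-dienoate (sets C4, C5, C10), lactol-ether closure of the aldehyde acid, allylic oxidation at C3, hydrogenation and face-selective ketone reduction (sets C3).
5. Ring order: ring A (Diels–Alder), then the temporary lactone ring, then ring B (key step).

Key step: step 12

Remark: eremophilane numbering is used throughout (ring A: C1–C5 and C10; ring B: C5–C10; side chain C11–C13; methyl C14 on C5, methyl C15 on C4).
Assumption: the oxazaborolidinium catalyst derived from (R)-α,α-diphenylprolinol is taken to shield the Cα-Re face of the formyl-bound s-trans enal; should the sense be the opposite, the (S)-catalyst is used and nothing else changes.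

**Step 1**
Reactants: 1 methyl sorbate (methyl (2E,4E)-hexa-2,4-dienoate)
Product: 2 methyl (3E)-hexa-3,5-dienoate
Conditions: LiN(i-Pr)2 (1.1 equiv), DMPU, THF, −78 °C; then AcOH, −78 °C
Reagents that add atoms: none
Why: Deconjugative isomerisation, in which deprotonation at the terminal methyl gives the extended enolate and kinetic protonation at the α-carbon moves the diene out of conjugation with the ester, leaving the (3E)-1-substituted butadiene.

**Step 2**
Reactants: 2 methyl (3E)-hexa-3,5-dienoate; 3 (E)-2-methylbut-2-enal
Product: 4 methyl 2-[(1S,5S,6R)-6-formyl-5,6-dimethylcyclohex-2-en-1-yl]acetate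
Conditions: (R)-3,3-diphenyl-1-(o-tolyl)tetrahydro-1H,3H-pyrrolo[1,2-c][1,3,2]oxazaborole·HNTf2 (20 mol %), CH2Cl2, −40 → −20 °C
Reagents that add atoms: none
Why: Enantioselective Diels–Alder reaction under chiral cationic oxazaborolidine catalysis, in which the substituted diene terminus bonds to the enal α-carbon (ortho orientation), the E geometry of the enal fixes the cis C4/C5 methyl pair, the endo (formyl) transition state places the acetate arm at C10 cis to the formyl group, and attack on the unshielded Cα-Si face sets the absolute configuration.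

**Step 3**
Reactants: 4 methyl 2-[(1S,5S,6R)-6-formyl-5,6-dimethylcyclohex-2-en-1-yl]acetate
Product: 5 2-[(1S,5S,6R)-6-formyl-5,6-dimethylcyclohex-2-en-1-yl]acetic acid (open form of the cyclic lactol)
Conditions: LiOH·H2O, THF/H2O, 0 °C → rt; then aqueous HCl to pH 3, 0 °C
Reagents that add atoms: lithium hydroxide, [Li+].[OH-]
Why: Ester saponification, which is safe here because the aldehyde sits on the quaternary C5 and has no α-hydrogen and none of the stereocentres is enolisable.

**Step 4**
Reactants: 5 2-[(1S,5S,6R)-6-formyl-5,6-dimethylcyclohex-2-en-1-yl]acetic acid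
Product: 6 cis-fused methoxy lactone with the C1=C2 double bond (1-methoxy-8,8a-dimethyl-4a,7,8,8a-tetrahydro-1H-isochromen-3(4H)-one; C4 methyl, C5 methyl and H-10 on one face; either C6 anomer)
Conditions: MeOH (10 equiv), TsOH·H2O (5 mol %), CH2Cl2, 3 Å molecular sieves, rt
Reagents that add atoms: methanol, CO
Why: Pseudo-ester formation, in which the δ-aldehydo acid reacts through its ring (lactol) tautomer and the lactol hydroxyl is exchanged for methoxyl under acid catalysis faster than the carboxyl group is esterified; the new acetal centre C6 needs no control because it becomes sp2 in step 12.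

**Step 5**
Reactants: 6 cis-fused methoxy lactone with the C1=C2 double bond
Product: 7 cis-fused methoxy lactone 1-en-3-one (1-methoxy-8,8a-dimethyl-4a,8a-dihydro-1H-isochromene-3,7(4H,8H)-dione)
Conditions: CrO3, 3,5-dimethylpyrazole, CH2Cl2, −20 °C
Reagents that add atoms: chromium trioxide, O=[Cr](=O)=O
Why: Allylic oxidation by the chromium trioxide–3,5-dimethylpyrazole complex, expected to give mainly the 1-en-3-one because C3 is the only allylic methylene whereas the other allylic position C10 is a tertiary ring-fusion C–H next to the quaternary C5 that cannot become a ketone, and the acylal survives the non-aqueous buffered medium.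

**Step 6**
Reactants: 7 cis-fused methoxy lactone 1-en-3-one
Product: 8 cis-fused methoxy lactone 3-ketone (1-methoxy-8,8a-dimethyl-4a,5,6,8a-tetrahydro-1H-isochromene-3,7(4H,8H)-dione)
Conditions: H2 (1 atm), Pd/C, EtOAc, rt
Reagents that add atoms: none
Why: Heterogeneous catalytic hydrogenation of the enone double bond, which creates no stereocentre, leaves lactone, acetal and ketone untouched, and keeps C4 (now α to the ketone) away from base.

**Step 7**
Reactants: 8 cis-fused methoxy lactone 3-ketone
Product: 9 cis-fused hydroxy methoxy lactone (7-hydroxy-1-methoxy-8,8a-dimethylhexahydro-1H-isochromen-3(4H)-one; eremophilane locants 3S,4R,5S,10R; C3 hydroxyl, C4 methyl, C5 methyl and H-10 on one face)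
Conditions: Li(s-Bu)3BH (1.1 equiv), THF, −78 °C; aqueous NH4Cl
Reagents that add atoms: none
Why: Diastereoselective ketone reduction by a bulky trialkylborohydride, which, as with 2-methylcyclohexanone, should deliver hydride to C3 from the face opposite the C4 and C5 methyl groups (equatorial attack on the chair with equatorial C4 methyl and axial C5 methyl) so that the new hydroxyl is cis to both methyls, while the lactone is not touched at −78 °C.

**Step 8**
Reactants: 10 methyl (S)-3-hydroxy-2-methylpropanoate
Product: 11 methyl (S)-3-(tert-butyldimethylsilyloxy)-2-methylpropanoate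
Conditions: TBSCl, imidazole, CH2Cl2, 0 °C → rt
Reagents that add atoms: tert-butyldimethylsilyl chloride, CC(C)(C)[Si](C)(C)Cl
Why: Silyl ether formation at the primary hydroxyl under imidazole catalysis, which does not touch the stereocentre.

**Step 9**
Reactants: 11 methyl (S)-3-(tert-butyldimethylsilyloxy)-2-methylpropanoate
Product: 12 (R)-3-(tert-butyldimethylsilyloxy)-2-methylpropan-1-ol
Conditions: i-Bu2AlH (2.2 equiv), CH2Cl2, −78 → 0 °C; aqueous Rochelle salt
Reagents that add atoms: none
Why: Hydride reduction of the ester to the primary alcohol, in which the aldehyde stage is passed as its aluminium hemiacetal at low temperature so that the α-stereocentre is not epimerised.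

**Step 10**
Reactants: 12 (R)-3-(tert-butyldimethylsilyloxy)-2-methylpropan-1-ol
Product: 13 (S)-tert-butyl(3-iodo-2-methylpropoxy)dimethylsilane
Conditions: I2, PPh3, imidazole, CH2Cl2, 0 °C → rt
Reagents that add atoms: iodine, II
Why: Appel-type iodination through the alkoxyphosphonium ion with SN2 displacement at the primary carbon, so the adjacent stereocentre is untouched.

**Step 11**
Reactants: 13 (S)-tert-butyl(3-iodo-2-methylpropoxy)dimethylsilane
Product: 14 dimethyl [(2S)-3-(tert-butyldimethylsilyloxy)-2-methylpropyl]phosphonate
Conditions: P(OMe)3 (neat, excess), 110 °C, MeI distilled off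
Reagents that add atoms: trimethyl phosphite, COP(OC)OC
Why: Michaelis–Arbuzov reaction, in which the phosphite displaces the primary iodide and the phosphonium ion is demethylated by iodide, giving the phosphonate with the future C11 stereocentre untouched.

**Step 12**
Reactants: 9 cis-fused hydroxy methoxy lactone; 14 dimethyl [(2S)-3-(tert-butyldimethylsilyloxy)-2-methylpropyl]phosphonate
Product: 17 (3S,4R,5R,10R,11R)-12-(tert-butyldimethylsilyloxy)-3-hydroxy-cis-eremophil-6-en-8-one, via lithiated phosphonate 15 (not isolated), via keto phosphonate aldehyde 16 (not isolated)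
Conditions: 14 (3.2 equiv), n-BuLi (3.1 equiv), THF, −78 °C; add 9, −78 °C → rt; then 50 °C
Reagents that add atoms: none
Why: Proposed new method: one equivalent of carbanion 15 deprotonates the free C3 hydroxyl (left unprotected so that it can be acylated directly in step 13), a second adds to the lactone carbonyl C8, and collapse of the tetrahedral adduct expels the C6 hemiacetal oxygen, which loses methoxide to unmask the C6 aldehyde while the third equivalent (or the methoxide) turns β-keto phosphonate 16 into its stabilised anion. That anion adds to the C6 aldehyde and the oxaphosphetane collapses (intramolecular Horner–Wadsworth–Emmons olefination), so that C7 takes the ring position held by the lactone oxygen and the C7–C8 and C6=C7 bonds are made in one flask. The closest known reactions are the phosphonate variant of the Fujimoto–Belleau synthesis of cyclohexenones from enol lactones and the lactone → β-keto phosphonate → Horner–Wadsworth–Emmons sequence; a lactol methyl ether (pseudo-ester) has not been shown as the acyl donor, which is why the step carries the label. Ring B closes by 6-exo-trig attack of the phosphonate-stabilised C7 on the aldehyde carbon C6, followed by elimination that leaves the new double bond endocyclic. No stereocentre is formed: C11 comes in with the reagent at the alcohol oxidation level, is never α to a carbonyl or to phosphorus and cannot epimerise, and C5 and C10 bear no acidic hydrogen. The step needs chemoselectivity only (attack at the lactone carbonyl and not at the acetal carbon, and deprotonation of 16 before carbanion reaches the aldehyde), which is secured because the acetal is inert to carbanions without a Lewis acid, the aldehyde appears only after acylation and is shielded by the quaternary C5, and the much more acidic keto phosphonate quenches residual carbanion at once.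

**Step 13**
Reactants: 17 (3S,4R,5R,10R,11R)-12-(tert-butyldimethylsilyloxy)-3-hydroxy-cis-eremophil-6-en-8-one; 18 angelic acid ((Z)-2-methylbut-2-enoic acid)
Product: 20 (3S,4R,5R,10R,11R)-3-angeloyloxy-12-(tert-butyldimethylsilyloxy)-cis-eremophil-6-en-8-one, via mixed anhydride 19 (not isolated)
Conditions: 18 (3 equiv), 2,4,6-Cl3C6H2COCl (3 equiv), Et3N (3.3 equiv), toluene, rt; then 17, 80 °C
Reagents that add atoms: none
Why: Yamaguchi-type esterification through the angelic 2,4,6-trichlorobenzoic anhydride without a nucleophilic catalyst, which should keep the Z double bond because no reversible conjugate addition to the angeloyl unit occurs, with the alcohol attacking the less hindered angeloyl carbonyl and no base-sensitive stereocentre present at this stage.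

**Step 14**
Reactants: 20 (3S,4R,5R,10R,11R)-3-angeloyloxy-12-(tert-butyldimethylsilyloxy)-cis-eremophil-6-en-8-one
Product: 21 (3S,4R,5R,10R,11R)-3-angeloyloxy-12-hydroxy-cis-eremophil-6-en-8-one
Conditions: HF·pyridine, pyridine, THF, 0 °C → rt
Reagents that add atoms: none
Why: Fluoride-mediated cleavage of the primary silyl ether in a buffered medium that leaves the angelate, the enone and the C11 stereocentre untouched.

**Step 15**
Reactants: 21 (3S,4R,5R,10R,11R)-3-angeloyloxy-12-hydroxy-cis-eremophil-6-en-8-one
Product: 23 (3S,4R,5R,10R,11R)-3-angeloyloxy-8-oxo-cis-eremophil-6-en-12-oic acid, via aldehyde 22 (not isolated)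
Conditions: TEMPO (2,2,6,6-tetramethylpiperidine-1-oxyl, 0.2 equiv), PhI(OAc)2 (2.5 equiv), MeCN/H2O (1:1), rt
Reagents that add atoms: water, O
Why: Oxoammonium (TEMPO) oxidation of the primary alcohol to the aldehyde and of its hydrate to the acid in one flask, so that the epimerisable β,γ-unsaturated aldehyde 22 is consumed as it forms in a weakly acidic medium while the electron-poor trisubstituted alkenes stay untouched.

**Step 16**
Reactants: 23 (3S,4R,5R,10R,11R)-3-angeloyloxy-8-oxo-cis-eremophil-6-en-12-oic acid
Product: 24 methyl (3S,4R,5R,10R,11R)-3-angeloyloxy-8-oxo-cis-eremophil-6-en-12-oate (CNP0323033.1)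
Conditions: TMSCHN2, MeOH/toluene (1:4), 0 °C
Reagents that add atoms: (trimethylsilyl)diazomethane, C[Si](C)(C)C=[N+]=[N-]
Why: Methyl ester formation by a diazoalkane (protonation by the acid, then O-alkylation of the carboxylate) under neutral conditions, which avoids base at C11 (now α to an ester and allylic) and keeps the angelate Z.

**Compound list**
1 | methyl sorbate (methyl (2E,4E)-hexa-2,4-dienoate) | COC(=O)/C=C/C=C/C | starting material
2 | methyl (3E)-hexa-3,5-dienoate | COC(=O)C/C=C/C=C | intermediate
3 | (E)-2-methylbut-2-enal | C/C=C(\C)C=O | starting material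
4 | methyl 2-[(1S,5S,6R)-6-formyl-5,6-dimethylcyclohex-2-en-1-yl]acetate | C1C=C[C@H](CC(=O)OC)[C@](C)(C=O)[C@H]1C | intermediate
5 | 2-[(1S,5S,6R)-6-formyl-5,6-dimethylcyclohex-2-en-1-yl]acetic acid | C1C=C[C@H](CC(=O)O)[C@](C)(C=O)[C@H]1C | intermediate
6 | cis-fused methoxy lactone with C1=C2 double bond (C6 anomer shown: methoxyl cis to C5 methyl) | C1C=C[C@@H]2CC(=O)O[C@@H](OC)[C@]2(C)[C@H]1C | intermediate
7 | cis-fused methoxy lactone 1-en-3-one | O=C1C=C[C@@H]2CC(=O)O[C@@H](OC)[C@]2(C)[C@H]1C | intermediate
8 | cis-fused methoxy lactone 3-ketone | O=C1CC[C@@H]2CC(=O)O[C@@H](OC)[C@]2(C)[C@H]1C | intermediate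
9 | cis-fused hydroxy methoxy lactone (key-step precursor; 3-OH, 4-Me, 5-Me, H-10 on one face) | O[C@H]1CC[C@@H]2CC(=O)O[C@@H](OC)[C@]2(C)[C@H]1C | intermediate
10 | methyl (S)-3-hydroxy-2-methylpropanoate | COC(=O)[C@@H](C)CO | starting material
11 | methyl (S)-3-(tert-butyldimethylsilyloxy)-2-methylpropanoate | COC(=O)[C@@H](C)CO[Si](C)(C)C(C)(C)C | intermediate
12 | (R)-3-(tert-butyldimethylsilyloxy)-2-methylpropan-1-ol | OC[C@@H](C)CO[Si](C)(C)C(C)(C)C | intermediate
13 | (S)-tert-butyl(3-iodo-2-methylpropoxy)dimethylsilane | IC[C@@H](C)CO[Si](C)(C)C(C)(C)C | intermediate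
14 | dimethyl [(2S)-3-(tert-butyldimethylsilyloxy)-2-methylpropyl]phosphonate (key-step precursor) | COP(=O)(OC)C[C@@H](C)CO[Si](C)(C)C(C)(C)C | intermediate
15 | lithiated phosphonate (α-lithio derivative of 14) | [Li+].COP(=O)(OC)[CH-][C@@H](C)CO[Si](C)(C)C(C)(C)C | intermediate
16 | keto phosphonate aldehyde (ring-opened: C8 ketone carrying the C7 phosphonate, free C6 aldehyde, free 3-OH; C7 epimers) | O[C@H]1CC[C@H](CC(=O)C([C@@H](C)CO[Si](C)(C)C(C)(C)C)P(=O)(OC)OC)[C@](C)(C=O)[C@H]1C | intermediate
17 | (3S,4R,5R,10R,11R)-12-(tert-butyldimethylsilyloxy)-3-hydroxy-cis-eremophil-6-en-8-one (key-step product) | O[C@H]1CC[C@@H]2CC(=O)C([C@@H](C)CO[Si](C)(C)C(C)(C)C)=C[C@]2(C)[C@H]1C | intermediate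
18 | angelic acid ((Z)-2-methylbut-2-enoic acid) | C/C=C(/C)C(=O)O | starting material
19 | angelic 2,4,6-trichlorobenzoic anhydride | C/C=C(/C)C(=O)OC(=O)c1c(Cl)cc(Cl)cc1Cl | intermediate
20 | (3S,4R,5R,10R,11R)-3-angeloyloxy-12-(tert-butyldimethylsilyloxy)-cis-eremophil-6-en-8-one | C/C=C(/C)C(=O)O[C@H]1CC[C@@H]2CC(=O)C([C@@H](C)CO[Si](C)(C)C(C)(C)C)=C[C@]2(C)[C@H]1C | intermediate
21 | (3S,4R,5R,10R,11R)-3-angeloyloxy-12-hydroxy-cis-eremophil-6-en-8-one | C/C=C(/C)C(=O)O[C@H]1CC[C@@H]2CC(=O)C([C@@H](C)CO)=C[C@]2(C)[C@H]1C | intermediate
22 | (3S,4R,5R,10R,11R)-3-angeloyloxy-8-oxo-cis-eremophil-6-en-12-al | C/C=C(/C)C(=O)O[C@H]1CC[C@@H]2CC(=O)C([C@@H](C)C=O)=C[C@]2(C)[C@H]1C | intermediate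
23 | (3S,4R,5R,10R,11R)-3-angeloyloxy-8-oxo-cis-eremophil-6-en-12-oic acid | C/C=C(/C)C(=O)O[C@H]1CC[C@@H]2CC(=O)C([C@@H](C)C(=O)O)=C[C@]2(C)[C@H]1C | intermediate
24 | methyl (3S,4R,5R,10R,11R)-3-angeloyloxy-8-oxo-cis-eremophil-6-en-12-oate | C/C=C(/C)C(=O)O[C@H]1CC[C@@H]2CC(=O)C([C@@H](C)C(=O)OC)=C[C@]2(C)[C@H]1C | target

**Step count**
Total: 16 steps. Longest linear sequence: 12 steps (steps 1–7, then 12–16); the phosphonate branch is steps 8–11.

**Steps most likely to fail**

Step 12 (Proposed new method). The carbanion may add to the freed aldehyde before the keto phosphonate is deprotonated, the lactone may be enolised and not acylated, or the hindered olefination may stall in the lithium medium. The fallback uses known reactions, sets out from 9 and comes back to the route at 17. Methanol, trimethyl orthoformate and catalytic TsOH open the pseudo-ester to the methyl ester dimethyl acetal F1. Acylation of the lithiated phosphonate 15 (3 equiv, THF, −78 °C) by this ordinary methyl ester gives the keto phosphonate acetal F2 with the aldehyde still masked. Pyridinium p-toluenesulfonate in wet acetone, chosen to spare the primary silyl ether, releases 16. LiCl and i-Pr2NEt in MeCN (Masamune–Roush conditions) then close ring B to 17.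

Step 5. Hydrogen abstraction may occur at the C10 ring-fusion position, or oxygen may be delivered to the other end of the allyl unit (allylic transposition), so that isomeric enones form. The fallback sets out from 6 and comes back at 7. SeO2 (catalytic) with t-BuOOH in CH2Cl2 hydroxylates by an ene reaction and a [2,3]-sigmatropic shift, which keeps the double bond in place and prefers CH2 over CH. It gives the C3 allylic alcohol F3 (expected mainly with the hydroxyl trans to the C4 methyl; either epimer serves). Dess–Martin periodinane then gives 7.

Step 2. The α,β-disubstituted enal may react too slowly, so that diene polymerisation competes, or facial discrimination by the catalyst may be insufficient. The fallback sets out from 2 and 3 and comes back at 6. Me2AlCl in CH2Cl2 (−78 → −20 °C) gives the racemic adduct F4 with the same ortho and endo preference. LiOH gives the racemic aldehyde acid F5. Heating with (−)-menthol and catalytic TsOH (toluene, water removal) gives diastereomeric menthyl lactol ethers, which are separated by crystallisation or chromatography; the one with the ring configuration of 6 is the menthyl lactol ether F6. Acid-catalysed exchange with methanol (MeOH, TsOH) then gives 6.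

**Further compounds**
F1 | step 12 | methyl ester dimethyl acetal (methyl 2-[2-(dimethoxymethyl)-4-hydroxy-2,3-dimethylcyclohexyl]acetate, ring configuration as in 9) | O[C@H]1CC[C@H](CC(=O)OC)[C@](C)(C(OC)OC)[C@H]1C
F2 | step 12 | keto phosphonate acetal (dimethyl acetal of 16) | O[C@H]1CC[C@H](CC(=O)C([C@@H](C)CO[Si](C)(C)C(C)(C)C)P(=O)(OC)OC)[C@](C)(C(OC)OC)[C@H]1C
F3 | step 5 | C3 allylic alcohol of 6 (hydroxyl trans to the C4 methyl) | O[C@@H]1C=C[C@@H]2CC(=O)O[C@@H](OC)[C@]2(C)[C@H]1C
F4 | step 2 | racemic Diels–Alder adduct (4 and its enantiomer) | C1C=C[C@H](CC(=O)OC)[C@](C)(C=O)[C@H]1C.C1C=C[C@@H](CC(=O)OC)[C@@](C)(C=O)[C@@H]1C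
F5 | step 2 | racemic aldehyde acid (5 and its enantiomer) | C1C=C[C@H](CC(=O)O)[C@](C)(C=O)[C@H]1C.C1C=C[C@@H](CC(=O)O)[C@@](C)(C=O)[C@@H]1C
F6 | step 2 | (−)-menthyl lactol ether with the ring configuration of 6 | C1C=C[C@@H]2CC(=O)O[C@@H](O[C@@H]3C[C@H](C)CC[C@H]3C(C)C)[C@]2(C)[C@H]1C
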